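**Numbering used throughout:** 1–21 are the compounds of the route (list after the steps). Ring A is the tetrahydrofuran (O1, C2–C5), ring B the 3,4,5-trimethoxyphenyl group, ring C the 3-hydroxy-4,5-dimethoxyphenyl group (C1′–C6′).

## Analysis of the target

The target 21 is a 2,3,4-trisubstituted tetrahydrofuran of the lariciresinol lignan type: C2 carries ring B, C3 a hydroxymethyl group, and C4 a CH2 group that links to C1′ of ring C. The three stereocentres are contiguous and (2R,3S,4S): ring B at C2 is trans to the CH2OH at C3, and that CH2OH is cis to the arylmethyl group at C4. The C2–O1 bond is a benzylic ether of an electron-rich arene, so acid can ionise it (epimerisation at C2, or Friedel–Crafts closure of ring C onto C2) and hydrogenolysis can cleave it; the free phenol on ring C is easily oxidised. The first difficulty is the cis relationship at C3/C4, which is not the thermodynamically preferred one and must be set under kinetic control together with the trans relationship at C2/C3. The second is that rings B and C differ by a single O-methyl group, so ring C needs one of three neighbouring oxygens left free. The strategy rests on ring C: C3′ (OH) sits next to C4′ and C5′ (both OMe), while C2′ and C6′ carry hydrogen. C3′, C4′, C5′ and C6′ therefore map onto the carbonyl carbon, the two enol ether carbons and the sp3 carbon of a squarate-derived cyclobutenone, and C1′/C2′ onto a 1,1-disubstituted alkene attached to C4 through the CH2 group, so ring C can be built last with its hydroxyl group free from the start.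

## Retrosynthetic reasoning

**21 ⇒ 20.** Only the Si–O bond of the primary alcohol is cut. The silyl ether is kept through ring C formation because a free CH2OH would react with the electrophilic chloride 16 and with the ketene 18. Removal by fluoride avoids the acid that endangers C2–O1.

**20 ⇒ 12 + 16.** Ring C is cut at C2′–C3′ and at C1′–C6′. Going backwards, phenol 20 is the tautomer of dienone 19, which is the 6π-closure product of dienylketene 18, which is the ring-opened form of alkenylcyclobutenone 17; 17 comes from stannane 12 and chloride 16 by cross-coupling. These two bonds are chosen because they join a four-carbon unit that already carries all three oxygens in the right order and leaves C3′ as the free OH. Cutting C4–CH2 or CH2–C1′ instead would demand a ready-made ring C with one oxygen protected differently from the other two. The forward reaction has to couple at the CH carbon of the four-membered ring and then open and re-close it under neutral conditions.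

**16 ⇒ 14 ⇒ 13.** The C–Cl bond is traced to C–OH, and the carbinol to one carbonyl of squarate 13. Because 13 is symmetric, mono-reduction raises no regiochemical question.

**12 ⇒ 11 ⇒ 10 ⇒ 8 ⇒ 7.** The C–Sn bond is traced to a terminal alkyne (tin to the internal carbon), the silyl ether to alcohol 10, the alkyne to the aldehyde of hydroxy aldehyde 9 (the open form of lactol 8) by one-carbon homologation, and the lactol to lactone 7. These are functional-group changes; the lactone is the form in which the next disconnection delivers the two side arms.

**7 ⇒ 5.** The C3–C4 bond of ring A (and the lactone C–O bond) is cut. A radical at C3, generated from an epoxide by a trivalent titanocene reagent, adds 5-exo to an enoate. This forms ring A, leaves CH2O on C3 and CH2C(=O) on C4, which are exactly the two arms needed, and sets C3 and C4 from C2 alone. Cutting C2–C3 or a ring C–O bond would leave the C3/C4 cis relationship to acyclic stereocontrol.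

**5 ⇒ 4 ⇒ 3.** The enoate C=C is cut by cross-metathesis of the allyl ether 4 with an acrylate ester, and the O–CH2 bond by O-allylation of epoxy alcohol 3. The two-step sequence avoids basic alkylation with a γ-halo enoate.

**3 ⇒ 2 ⇒ 1.** The epoxide oxygen is introduced by kinetic-resolution epoxidation of racemic allylic alcohol 2, which comes from aldehyde 1 and a vinyl Grignard reagent. Only the carbinol centre matters: it becomes C2 and controls everything else. The epoxide centre is destroyed when the radical forms.

## Alternatives that were turned down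

**Alternative 1:** tandem conjugate addition–alkylation on a chiral butenolide.
- Disconnection: C2–C3 and the bond from C4 to the benzylic CH2.
- Forward key step: dithiane A2, after lithiation, adds to the β-carbon of the menthyloxy butenolide A1 anti to the acetal substituent; the enolate is then alkylated by benzylic bromide A3 anti to the new group, giving the all-trans lactone A4.
- For it: two C–C bonds and both C3 and C4 are set in one flask from three fragments, with absolute control from an auxiliary. On convergence, and on not wasting half the material in a resolution, it is stronger than the chosen route.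
- Against it: C2 is not set, because the dithiane carbon is achiral. After reduction of lactone and acetal and unmasking of the ketone, C2 must be created late by reduction and ring closure through a benzylic cation or oxocarbenium ion, the conditions under which ring C can attack C2. It also needs A3, a ring C building block with one oxygen already differentiated, and a final debenzylation that competes with hydrogenolysis of C2–O1. Five or six steps follow the key step.
- Comparison: overall length is similar. The chosen route sets C2 first, uses no acid after ring A exists, and needs no phenol protecting group.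

**Alternative 2:** ketene [2+2] cycloaddition on a dihydrofuran.
- Disconnection: both exocyclic C–C bonds at C3 and C4 of a preformed ring A.
- Forward key step: dichloroketene A6 adds across C3=C4 of dihydrofuran A5 on the face away from ring B, giving the cis-fused cyclobutanone A7.
- For it: A5 is reachable in very few steps by catalytic asymmetric arylation, and cis fusion guarantees C3/C4 cis while the aryl group directs C2/C3 trans. On speed of setting the three stereocentres it is stronger.
- Against it: C3 and C4 of A5 are electronically almost equivalent, and the required orientation places the bulky CCl2 terminus on the more hindered C3, so regiocontrol is doubtful. The alkene, flanked by two ether carbons, is a poor partner for the electrophilic ketene. After ring cleavage the CHCl2 group must become CH2OH and the acyl carbon must be arylated and deoxygenated, again with a differentiated ring C and with reductive or acidic conditions next to C2–O1.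
- Comparison: it is not shorter in the end. The chosen route has unambiguous regiochemistry in ring A formation.

**Alternative 3:** radical cyclisation onto a cinnamyl ether.
- Disconnection: C3–C4, as in the chosen ring A construction, but with ring C already present in the acceptor arm.
- Forward key step: the trivalent titanium reagent of step 5 opens the epoxide of cinnamyl ether A8 (made from epoxy alcohol 3); the C3 radical closes 5-exo onto the styrene and the benzylic radical is reduced, giving the O-benzyl ether A9 of the target.
- For it: the whole skeleton and all three stereocentres are present after one step, through the same transition state as step 5, and only deprotection remains. On step economy it is clearly stronger than the chosen route (roughly half the longest linear sequence), and on stereocontrol it is equal.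
- Against it: the ring C fragment of A8 must be bought or made with one of three oxygens masked differently, and it becomes the longest branch. Hydrogenolytic debenzylation competes with cleavage of the C2–O1 benzylic ether, and Lewis acid debenzylation risks ionising C2. A styrene is also a less electrophilic trap for the nucleophilic β-oxy alkyl radical than an enoate, so premature reduction of the radical is more likely.
- Comparison: the chosen route is longer. What it offers in return is ring C built from symmetric squarate 13 with the phenol free by construction, no phenol protecting group at any stage, and a common stannane 12 from which ring C analogues can be made.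

Key step: step 12

Remark: the alkyl groups on tin are spectators, so stannane 12 is carried as its trimethylstannyl derivative; all ring A intermediates are numbered as in the target.

## Route

Step 1
Reactants: 1 3,4,5-trimethoxybenzaldehyde
Product: 2 rac-1-(3,4,5-trimethoxyphenyl)prop-2-en-1-ol
Conditions: CH2=CHMgBr (1.2 equiv), THF, 0 °C; aq. NH4Cl
Reagents that add atoms: vinylmagnesium bromide, C=C[Mg]Br
Why: 1,2-addition of a Grignard reagent to a non-enolisable aryl aldehyde; the racemate is wanted because step 2 resolves it.

Step 2
Reactants: 2 rac-1-(3,4,5-trimethoxyphenyl)prop-2-en-1-ol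
Product: 3 (S)-[(R)-oxiran-2-yl](3,4,5-trimethoxyphenyl)methanol
Conditions: Ti(OiPr)4 (0.2 equiv), L-(+)-diisopropyl tartrate (0.24 equiv), tBuOOH (0.45 equiv), 4 Å MS, CH2Cl2, −20 °C; stopped short of half conversion; unreacted (S)-2 removed by chromatography
Reagents that add atoms: tert-butyl hydroperoxide, CC(C)(C)OO
Why: Sharpless kinetic resolution: with the L-(+)-tartrate catalyst the (R)-enantiomer of 2 is the matched one and is epoxidised with erythro selectivity, while the (S)-enantiomer reacts slowly and is left behind. The carbinol centre retained here becomes C2 of the target; the epoxide centre is erased in step 5.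

Step 3
Reactants: 3 (S)-[(R)-oxiran-2-yl](3,4,5-trimethoxyphenyl)methanol
Product: 4 (R)-2-[(S)-(prop-2-en-1-yloxy)(3,4,5-trimethoxyphenyl)methyl]oxirane
Conditions: NaH (1.2 equiv), allyl bromide (1.5 equiv), Bu4NI (cat.), THF, 0 °C → rt
Reagents that add atoms: allyl bromide, C=CCBr
Why: Williamson etherification of the secondary alkoxide with a reactive allylic halide; in THF at low temperature alkylation should outrun Payne migration of the epoxide, as with other 1,2-epoxy-3-ols.

Step 4
Reactants: 4 (R)-2-[(S)-(prop-2-en-1-yloxy)(3,4,5-trimethoxyphenyl)methyl]oxirane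
Product: 5 ethyl (E)-4-{(S)-[(R)-oxiran-2-yl](3,4,5-trimethoxyphenyl)methoxy}but-2-enoate
Conditions: ethyl acrylate (4 equiv), second-generation Hoveyda–Grubbs catalyst RuCl2(H2IMes)(=CH-C6H4-2-OiPr) (3 mol%), CH2Cl2, 40 °C
Reagents that add atoms: ethyl acrylate, C=CC(=O)OCC
Why: Olefin cross-metathesis between a terminal allyl ether and an electron-poor acrylate favours the cross product and the (E)-enoate; the epoxide and the benzylic ether are inert to the ruthenium carbene.

Step 5
Reactants: 5 ethyl (E)-4-{(S)-[(R)-oxiran-2-yl](3,4,5-trimethoxyphenyl)methoxy}but-2-enoate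
Product: 7 cis-fused δ-lactone joining the C3 CH2O arm to the C4 CH2C(=O) arm of (2R,3S,4S)-2-(3,4,5-trimethoxyphenyl)tetrahydrofuran, via hydroxy ester 6 (not isolated)
Conditions: Cp2TiCl2 (2.5 equiv), Zn dust, THF, rt, the green Cp2TiCl solution added slowly to 5; aq. NaH2PO4; then pyridinium p-toluenesulfonate (cat.), toluene, 50 °C
Reagents that add atoms: none
Why: Reductive epoxide opening by Cp2TiCl (Nugent–RajanBabu reaction) gives the secondary β-titanoxy radical at C3, which closes 5-exo-trig onto the enoate β-carbon to form C3–C4; a second Cp2TiCl reduces the α-ester radical to a titanium enolate that is protonated on work-up. In the chair-like Beckwith–Houk transition state ring B at C2 is pseudo-equatorial and the CH2OTi group is cis to the acceptor arm, which sets C3 and C4 (ring B trans to CH2O, CH2O cis to CH2CO2Et). Lactonisation of the cis pair to 7 gives a handle for separating any minor isomer.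

Step 6
Reactants: 7 cis-fused δ-lactone
Product: 8 lactol of 7 (both anomers)
Conditions: iBu2AlH (1.1 equiv), CH2Cl2, −78 °C; aq. potassium sodium tartrate
Reagents that add atoms: none
Why: Partial reduction of a δ-lactone by iBu2AlH at −78 °C stops at the tetrahedral aluminate and gives the lactol on work-up; ethers and arenes are untouched.

Step 7
Reactants: 8 lactol
Product: 10 [(2R,3S,4S)-4-(prop-2-yn-1-yl)-2-(3,4,5-trimethoxyphenyl)tetrahydrofuran-3-yl]methanol, via hydroxy aldehyde 9 (not isolated)
Conditions: dimethyl (1-diazo-2-oxopropyl)phosphonate (2 equiv), K2CO3 (3 equiv), MeOH, 0 °C → rt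
Reagents that add atoms: Ohira–Bestmann reagent, CC(=O)C(=[N+]=[N-])P(=O)(OC)OC
Why: Seyferth–Gilbert homologation in the Ohira–Bestmann form: the lactol is in equilibrium with hydroxy aldehyde 9, whose CHO becomes C≡CH through a diazoalkene and 1,2-hydrogen shift of the alkylidene carbene. No stereocentre is α to the aldehyde, so the carbonate base cannot epimerise anything.

Step 8
Reactants: 10 [(2R,3S,4S)-4-(prop-2-yn-1-yl)-2-(3,4,5-trimethoxyphenyl)tetrahydrofuran-3-yl]methanol
Product: 11 tert-butyl(dimethyl){[(2R,3S,4S)-4-(prop-2-yn-1-yl)-2-(3,4,5-trimethoxyphenyl)tetrahydrofuran-3-yl]methoxy}silane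
Conditions: TBSCl (1.2 equiv), imidazole (2.5 equiv), DMF, rt
Reagents that add atoms: tert-butyldimethylsilyl chloride, CC(C)(C)[Si](C)(C)Cl
Why: Standard silylation of a primary alcohol; the silyl ether shields the hydroxyl from chloride 16 and ketene 18 in step 12 and is removable without acid.

Step 9
Reactants: 11 tert-butyl(dimethyl){[(2R,3S,4S)-4-(prop-2-yn-1-yl)-2-(3,4,5-trimethoxyphenyl)tetrahydrofuran-3-yl]methoxy}silane
Product: 12 tert-butyl(dimethyl){[(2R,3S,4S)-2-(3,4,5-trimethoxyphenyl)-4-[2-(trimethylstannyl)prop-2-en-1-yl]tetrahydrofuran-3-yl]methoxy}silane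
Conditions: Me3SnCu·SMe2 (2 equiv; from Me3SnSnMe3, MeLi, then CuBr·SMe2, THF, −78 °C), MeOH (60 equiv), THF, −78 → −63 °C; aq. NH4Cl/NH3 (pH 8)
Reagents that add atoms: (trimethylstannyl)copper–dimethyl sulfide complex, C[Sn](C)(C)[Cu].CSC
Why: syn-Stannylcupration of the terminal alkyne places tin on the internal carbon and copper on the terminal one, and methanol protonates the alkenylcopper as it forms, which fixes the kinetic regiochemistry and gives the 2-stannyl-1-alkene. A copper-mediated addition is preferred to catalytic hydrostannation because 11 has no propargylic heteroatom to steer tin to the internal carbon.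

Step 10
Reactants: 13 dimethyl squarate (3,4-dimethoxycyclobut-3-ene-1,2-dione)
Product: 14 rac-4-hydroxy-2,3-dimethoxycyclobut-2-en-1-one
Conditions: LiAlH(OtBu)3 (1.05 equiv), THF, −78 → −20 °C; cold aq. NH4Cl; used crude
Reagents that add atoms: none
Why: Mono-reduction of one carbonyl of the symmetric dione by a hindered single-hydride reagent; the product is a vinylogous ester and should resist further reduction at low temperature.

Step 11
Reactants: 14 rac-4-hydroxy-2,3-dimethoxycyclobut-2-en-1-one
Product: 16 rac-4-chloro-2,3-dimethoxycyclobut-2-en-1-one, via mesylate 15 (not isolated)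
Conditions: MsCl (1.2 equiv), LiCl (3 equiv), 2,4,6-collidine (1.5 equiv), DMF, 0 °C; cold extraction; used at once
Reagents that add atoms: lithium chloride, [Li+].[Cl-]
Why: Chlorodehydroxylation of an allylic alcohol under non-acidic conditions: the mesylate is formed and displaced by chloride in the same flask. Acid is avoided because it would ionise C4 and expel methanol.

Step 12
Reactants: 12 tert-butyl(dimethyl){[(2R,3S,4S)-2-(3,4,5-trimethoxyphenyl)-4-[2-(trimethylstannyl)prop-2-en-1-yl]tetrahydrofuran-3-yl]methoxy}silane; 16 rac-4-chloro-2,3-dimethoxycyclobut-2-en-1-one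
Product: 20 5-{[(3S,4S,5R)-4-{[tert-butyl(dimethyl)silyl]oxymethyl}-5-(3,4,5-trimethoxyphenyl)tetrahydrofuran-3-yl]methyl}-2,3-dimethoxyphenol (O-silyl ether of the target), via alkenylcyclobutenone 17 (not isolated), via dienylketene 18 (not isolated), via cyclohexadienone 19 (not isolated)
Conditions: Pd2(dba)3 (2.5 mol%), tri(2-furyl)phosphine (10 mol%), 16 (1.5 equiv), 1,4-dioxane, 50 °C, then 100 °C
Reagents that add atoms: none
Why: Zerovalent palladium ionises the C–Cl bond of 16 to an oxocyclobutenyl-palladium chloride, the alkenyl group of 12 is transferred from tin, and reductive elimination at the CH terminus forms C1′–C6′ in 17; this is the known Stille coupling of 4-chlorocyclobutenones with alkenylstannanes. Coupling at that terminus rather than at the methoxy-bearing one is expected because it avoids a quaternary centre and keeps the vinylogous ester. On warming, 17 opens by conrotatory 4π electrocyclisation to dienylketene 18. The ketene carbon and the terminal CH2 then join by thermal disrotatory 6π electrocyclisation, which forms C2′–C3′ and closes ring C as the six-membered carbocycle 19, and tautomerisation of 19 gives the phenol. No stereocentre is created: the sp3 centre of 17 is transient, and C2, C3 and C4 of ring A are remote and are not ionised under these neutral conditions. The selectivity needed is constitutional only: ring opening is reversible, so the ketene isomer with the alkenyl group turned outward re-closes to 17 and material drains through the isomer that can cyclise, while the pattern OH at C3′, OMe at C4′ and C5′, H at C2′ and C6′ is dictated by the connectivity of 17. The weakly donating tri(2-furyl)phosphine is chosen to speed transmetalation of the hindered 1,1-disubstituted alkenylstannane.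

Step 13
Reactants: 20 O-silyl ether of the target
Product: 21 [(2R,3S,4S)-4-(3-hydroxy-4,5-dimethoxybenzyl)-2-(3,4,5-trimethoxyphenyl)tetrahydrofuran-3-yl]methanol
Conditions: Bu4NF (1.2 equiv), THF, 0 °C → rt, under argon; aq. NH4Cl
Reagents that add atoms: none
Why: Fluoride cleaves the primary silyl ether through a pentacoordinate silicate; the non-acidic conditions leave the C2–O1 benzylic ether and the three stereocentres untouched.

## Compound list

1 | 3,4,5-trimethoxybenzaldehyde | COc1cc(C=O)cc(OC)c1OC | starting material
2 | rac-1-(3,4,5-trimethoxyphenyl)prop-2-en-1-ol | C=CC(O)c1cc(OC)c(OC)c(OC)c1 | intermediate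
3 | (S)-[(R)-oxiran-2-yl](3,4,5-trimethoxyphenyl)methanol | O[C@@H](c1cc(OC)c(OC)c(OC)c1)[C@H]2CO2 | intermediate
4 | (R)-2-[(S)-(prop-2-en-1-yloxy)(3,4,5-trimethoxyphenyl)methyl]oxirane | C=CCO[C@@H](c1cc(OC)c(OC)c(OC)c1)[C@H]2CO2 | intermediate
5 | ethyl (E)-4-{(S)-[(R)-oxiran-2-yl](3,4,5-trimethoxyphenyl)methoxy}but-2-enoate | CCOC(=O)/C=C/CO[C@@H](c1cc(OC)c(OC)c(OC)c1)[C@H]2CO2 | intermediate
6 | ethyl [(2R,3S,4S)-3-(hydroxymethyl)-2-(3,4,5-trimethoxyphenyl)tetrahydrofuran-4-yl]acetate | CCOC(=O)C[C@@H]1CO[C@@H](c2cc(OC)c(OC)c(OC)c2)[C@@H]1CO | intermediate (not isolated)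
7 | cis-fused δ-lactone of 6 (C3 CH2O joined to C4 CH2C=O; 2R,3S,4S in ring A numbering) | O=C1C[C@@H]2CO[C@@H](c3cc(OC)c(OC)c(OC)c3)[C@@H]2CO1 | intermediate
8 | lactol of 7 (both anomers) | OC1C[C@@H]2CO[C@@H](c3cc(OC)c(OC)c(OC)c3)[C@@H]2CO1 | intermediate
9 | [(2R,3S,4S)-3-(hydroxymethyl)-2-(3,4,5-trimethoxyphenyl)tetrahydrofuran-4-yl]acetaldehyde | O=CC[C@@H]1CO[C@@H](c2cc(OC)c(OC)c(OC)c2)[C@@H]1CO | intermediate (not isolated)
10 | [(2R,3S,4S)-4-(prop-2-yn-1-yl)-2-(3,4,5-trimethoxyphenyl)tetrahydrofuran-3-yl]methanol | C#CC[C@@H]1CO[C@@H](c2cc(OC)c(OC)c(OC)c2)[C@@H]1CO | intermediate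
11 | tert-butyl(dimethyl){[(2R,3S,4S)-4-(prop-2-yn-1-yl)-2-(3,4,5-trimethoxyphenyl)tetrahydrofuran-3-yl]methoxy}silane | C#CC[C@@H]1CO[C@@H](c2cc(OC)c(OC)c(OC)c2)[C@@H]1CO[Si](C)(C)C(C)(C)C | intermediate
12 | tert-butyl(dimethyl){[(2R,3S,4S)-2-(3,4,5-trimethoxyphenyl)-4-[2-(trimethylstannyl)prop-2-en-1-yl]tetrahydrofuran-3-yl]methoxy}silane | C=C(C[C@@H]1CO[C@@H](c2cc(OC)c(OC)c(OC)c2)[C@@H]1CO[Si](C)(C)C(C)(C)C)[Sn](C)(C)C | intermediate
13 | dimethyl squarate | COC1=C(OC)C(=O)C1=O | starting material
14 | rac-4-hydroxy-2,3-dimethoxycyclobut-2-en-1-one | COC1=C(OC)C(O)C1=O | intermediate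
15 | rac-4-(methanesulfonyloxy)-2,3-dimethoxycyclobut-2-en-1-one | COC1=C(OC)C(OS(C)(=O)=O)C1=O | intermediate (not isolated)
16 | rac-4-chloro-2,3-dimethoxycyclobut-2-en-1-one | COC1=C(OC)C(Cl)C1=O | intermediate
17 | 4-alkenyl-2,3-dimethoxycyclobut-2-en-1-one carrying the ring A unit (both epimers at the ring CH) | COC1=C(OC)C(C(=C)C[C@@H]2CO[C@@H](c3cc(OC)c(OC)c(OC)c3)[C@@H]2CO[Si](C)(C)C(C)(C)C)C1=O | intermediate (not isolated)
18 | dienylketene from 17, alkenyl group cis to the ketene-bearing carbon | O=C=C(OC)/C(OC)=C\C(=C)C[C@@H]1CO[C@@H](c2cc(OC)c(OC)c(OC)c2)[C@@H]1CO[Si](C)(C)C(C)(C)C | intermediate (not isolated)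
19 | 2,3-dimethoxy-5-substituted cyclohexa-2,4-dien-1-one (keto tautomer of 20) | O=C1CC(C[C@@H]2CO[C@@H](c3cc(OC)c(OC)c(OC)c3)[C@@H]2CO[Si](C)(C)C(C)(C)C)=CC(OC)=C1OC | intermediate (not isolated)
20 | O-tert-butyldimethylsilyl ether of the target (free phenol) | COc1cc(C[C@@H]2CO[C@@H](c3cc(OC)c(OC)c(OC)c3)[C@@H]2CO[Si](C)(C)C(C)(C)C)cc(O)c1OC | intermediate
21 | [(2R,3S,4S)-4-(3-hydroxy-4,5-dimethoxybenzyl)-2-(3,4,5-trimethoxyphenyl)tetrahydrofuran-3-yl]methanol | COc1cc(C[C@@H]2CO[C@@H](c3cc(OC)c(OC)c(OC)c3)[C@@H]2CO)cc(O)c1OC | target

## Step count and least certain steps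

Total step count: 13. Longest linear sequence: 11 (steps 1–9, 12, 13); the squarate branch is steps 10 and 11.

**Step 12 (key step).** The most likely failure is decomposition of the labile chloride 16 (loss of chloride or methanol, hydrolysis) running faster than the slow transmetalation of the hindered 1,1-disubstituted alkenylstannane, together with protodestannylation of 12 by traces of acid. The fallback gives up building ring C on the molecule and brings it in ready-made. Commercial 3-hydroxy-4,5-dimethoxybenzaldehyde is methylenated (Ph3P=CH2, two equivalents) to 5-ethenyl-2,3-dimethoxyphenol F1 and silylated to tert-butyl(5-ethenyl-2,3-dimethoxyphenoxy)dimethylsilane F2. Setting out from allyl ether 4, cross-metathesis with F2 under the catalyst of step 4 should give the (E)-cinnamyl epoxy ether F3. Cp2TiCl cyclisation as in step 5 (the benzylic radical formed after 5-exo closure is reduced and protonated) should give the aryl silyl ether F4, and Bu4NF returns to the route at target 21.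

**Step 11.** Ionisation at C4 during sulfonylation or work-up can lead to loss of methanol, allylic transposition or hydrolysis, so that the chloride does not survive handling. The fallback sets out from 14: acetylation (Ac2O, pyridine, 0 °C) gives 4-acetoxy-2,3-dimethoxycyclobut-2-en-1-one F5, which should tolerate isolation. Under the conditions of step 12 with LiCl in DMF, zerovalent palladium ionises the allylic acetate to the same oxocyclobutenyl-palladium species, so coupling with 12 and heating rejoins the route at 20.

**Step 5.** Two processes threaten it: reduction of the β-titanoxy radical by a second Cp2TiCl before it cyclises, followed by elimination to the alkene (deoxygenation), and incomplete facial control in the 5-exo closure giving the C3/C4 trans isomer. The fallback replaces the metal-mediated radical generation by a tin hydride chain. Setting out from 5, the epoxide is hydrolysed (water, Co(salen)OAc with trivalent cobalt, salen = N,N′-bis(3,5-di-tert-butylsalicylidene)cyclohexane-1,2-diamine dianion) to ethyl (E)-4-{[(1S,2R)-2,3-dihydroxy-1-(3,4,5-trimethoxyphenyl)propyl]oxy}but-2-enoate F6. 1,1′-Thiocarbonyldiimidazole closes F6 to the cyclic thionocarbonate F7. Bu3SnH/AIBN in refluxing benzene at high dilution fragments F7 to the secondary C3 radical (Barton–McCombie type), which cyclises as before and is reduced by the tin hydride. Aqueous NaHCO3 hydrolysis of the stannyl thiolcarbonate and lactonisation as in step 5 rejoin the route at 7.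

**Step 2.** Enantiomer discrimination may be too low for an aryl vinyl carbinol to give 3 in high enantiomeric purity at a practical conversion, and the benzylic epoxy alcohol may be opened by the Lewis acidic catalyst on prolonged contact. The fallback harvests the other component of the resolution. Setting out from 2, the reaction is run with D-(−)-diisopropyl tartrate and 0.65 equiv tBuOOH so that the (S)-enantiomer is consumed and (R)-1-(3,4,5-trimethoxyphenyl)prop-2-en-1-ol F8 is recovered. F8 is then epoxidised to completion with the matched L-(+)-tartrate catalyst, which also filters out residual wrong enantiomer, and the route is rejoined at 3.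

**Step 7.** The six-membered lactol may open too reluctantly, so that the diazophosphonate anion decomposes before it condenses with the small equilibrium amount of 9. The fallback avoids a lactol altogether. Setting out from 7, Me(MeO)NH·HCl/AlMe3 opens the lactone to the hydroxy Weinreb amide F9, TBSCl/imidazole gives its silyl ether F10, and iBu2AlH at −78 °C gives the free aldehyde F11. The Ohira–Bestmann reaction on F11 then rejoins the route at 11.

## Further compounds

F1 | step 12 | 5-ethenyl-2,3-dimethoxyphenol | C=Cc1cc(O)c(OC)c(OC)c1
F2 | step 12 | tert-butyl(5-ethenyl-2,3-dimethoxyphenoxy)dimethylsilane | C=Cc1cc(OC)c(OC)c(O[Si](C)(C)C(C)(C)C)c1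
F3 | step 12 | (R)-2-[(S)-{[(E)-3-(3-{[tert-butyl(dimethyl)silyl]oxy}-4,5-dimethoxyphenyl)prop-2-en-1-yl]oxy}(3,4,5-trimethoxyphenyl)methyl]oxirane | COc1cc(/C=C/CO[C@@H](c2cc(OC)c(OC)c(OC)c2)[C@H]3CO3)cc(O[Si](C)(C)C(C)(C)C)c1OC
F4 | step 12 | [(2R,3S,4S)-4-(3-{[tert-butyl(dimethyl)silyl]oxy}-4,5-dimethoxybenzyl)-2-(3,4,5-trimethoxyphenyl)tetrahydrofuran-3-yl]methanol | COc1cc(C[C@@H]2CO[C@@H](c3cc(OC)c(OC)c(OC)c3)[C@@H]2CO)cc(O[Si](C)(C)C(C)(C)C)c1OC
F5 | step 11 | rac-4-acetoxy-2,3-dimethoxycyclobut-2-en-1-one | COC1=C(OC)C(OC(C)=O)C1=O
F6 | step 5 | ethyl (E)-4-{[(1S,2R)-2,3-dihydroxy-1-(3,4,5-trimethoxyphenyl)propyl]oxy}but-2-enoate | CCOC(=O)/C=C/CO[C@@H](c1cc(OC)c(OC)c(OC)c1)[C@H](O)CO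
F7 | step 5 | ethyl (E)-4-{(S)-[(4R)-2-thioxo-1,3-dioxolan-4-yl](3,4,5-trimethoxyphenyl)methoxy}but-2-enoate | CCOC(=O)/C=C/CO[C@@H](c1cc(OC)c(OC)c(OC)c1)[C@H]2COC(=S)O2
F8 | step 2 | (R)-1-(3,4,5-trimethoxyphenyl)prop-2-en-1-ol | O[C@@H](c1cc(OC)c(OC)c(OC)c1)C=C
F9 | step 7 | 2-[(2R,3S,4S)-3-(hydroxymethyl)-2-(3,4,5-trimethoxyphenyl)tetrahydrofuran-4-yl]-N-methoxy-N-methylacetamide | CON(C)C(=O)C[C@@H]1CO[C@@H](c2cc(OC)c(OC)c(OC)c2)[C@@H]1CO
F10 | step 7 | O-tert-butyldimethylsilyl ether of F9 | CON(C)C(=O)C[C@@H]1CO[C@@H](c2cc(OC)c(OC)c(OC)c2)[C@@H]1CO[Si](C)(C)C(C)(C)C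
F11 | step 7 | [(2R,3S,4S)-3-{[tert-butyl(dimethyl)silyl]oxymethyl}-2-(3,4,5-trimethoxyphenyl)tetrahydrofuran-4-yl]acetaldehyde | O=CC[C@@H]1CO[C@@H](c2cc(OC)c(OC)c(OC)c2)[C@@H]1CO[Si](C)(C)C(C)(C)C
A1 | alternative 1 | (5S)-5-{[(1S,2R,5S)-5-methyl-2-(propan-2-yl)cyclohexyl]oxy}furan-2(5H)-one | O=C1O[C@H](O[C@H]2C[C@@H](C)CC[C@@H]2C(C)C)C=C1
A2 | alternative 1 | 2-(3,4,5-trimethoxyphenyl)-1,3-dithiane | COc1cc(C2SCCCS2)cc(OC)c1OC
A3 | alternative 1 | 1-(benzyloxy)-5-(bromomethyl)-2,3-dimethoxybenzene | COc1cc(CBr)cc(OCc2ccccc2)c1OC
A4 | alternative 1 | trans,trans-3-[3-(benzyloxy)-4,5-dimethoxybenzyl]-5-[(1S,2R,5S)-menthyloxy]-4-[2-(3,4,5-trimethoxyphenyl)-1,3-dithian-2-yl]dihydrofuran-2(3H)-one | O=C1O[C@H](O[C@H]2C[C@@H](C)CC[C@@H]2C(C)C)[C@@H](C2(c3cc(OC)c(OC)c(OC)c3)SCCCS2)[C@@H]1Cc1cc(OC)c(OC)c(OCc2ccccc2)c1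
A5 | alternative 2 | (R)-2-(3,4,5-trimethoxyphenyl)-2,5-dihydrofuran | C1=C[C@H](c2cc(OC)c(OC)c(OC)c2)OC1
A6 | alternative 2 | dichloroketene | ClC(Cl)=C=O
A7 | alternative 2 | cis-fused 7,7-dichloro-2-(3,4,5-trimethoxyphenyl)-3-oxabicyclo[3.2.0]heptan-6-one, aryl exo | O=C1[C@@H]2CO[C@@H](c3cc(OC)c(OC)c(OC)c3)[C@@H]2C1(Cl)Cl
A8 | alternative 3 | (R)-2-[(S)-{[(E)-3-(3-(benzyloxy)-4,5-dimethoxyphenyl)prop-2-en-1-yl]oxy}(3,4,5-trimethoxyphenyl)methyl]oxirane | COc1cc(/C=C/CO[C@@H](c2cc(OC)c(OC)c(OC)c2)[C@H]3CO3)cc(OCc4ccccc4)c1OC
A9 | alternative 3 | [(2R,3S,4S)-4-(3-(benzyloxy)-4,5-dimethoxybenzyl)-2-(3,4,5-trimethoxyphenyl)tetrahydrofuran-3-yl]methanol | COc1cc(C[C@@H]2CO[C@@H](c3cc(OC)c(OC)c(OC)c3)[C@@H]2CO)cc(OCc2ccccc2)c1OC
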